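The ten-membered carbocycle (ring A) is disconnected at C2–C3, the one ring bond whose two carbons are both allylic, C2 to the C1=C10 alkene and C3 to the C4=C5 alkene. A nitrogen atom placed between them lets the ring be closed first as an eleven-membered bis-allylic amine by simple N-alkylation. Nitrogen deletion with an anomeric amide then expels N2 from the isodiazene and joins the two allyl termini, giving the germacrane 1,5-diene in one operation without touching C6, C7 or C8. The precursor is this azacycle, fused to the saturated trans-lactone (ring B) and carrying TBS ethers at O6 and O15.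

Key step: step 20

Remark: germacrane numbering is used throughout; both hydroxyls of the key-step pair are carried as TBS ethers so that they leave together and the labile ester goes on last; (phenylselanyl)acetic acid, tert-butyldimethyl(prop-2-yn-1-yloxy)silane and the anomeric amide are assumed to be purchasable.

Step 1
Reactants: 1 (S)-epichlorohydrin; 2 ethynyltrimethylsilane
Product: 3 (S)-1-chloro-5-(trimethylsilyl)pent-4-yn-2-ol
Conditions: 2, n-BuLi, THF, −78 °C; BF3·OEt2; then 1, −78 °C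
Reagents that add atoms: none
Why: BF3-promoted SN2 opening of the epoxide by the lithium acetylide at its unsubstituted carbon (epoxide alkynylation) leaves the C–Cl bond and the stereocentre, the future C8, untouched.

Step 2
Reactants: 3 (S)-1-chloro-5-(trimethylsilyl)pent-4-yn-2-ol
Product: 4 (S)-1-chloropent-4-yn-2-ol
Conditions: Bu4NF, AcOH, THF, 0 °C
Reagents that add atoms: none
Why: Fluoride-induced protodesilylation of the alkynylsilane, buffered with acetic acid so that the chlorohydrin should not close to the epoxide.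

Step 3
Reactants: 4 (S)-1-chloropent-4-yn-2-ol
Product: 6 (2E,5S)-6-chloro-3-methylhex-2-ene-1,5-diol, via alkenyldimethylalane 5 (not isolated)
Conditions: Me3Al, Cp2ZrCl2 (cat.), CH2Cl2, 0 °C to rt; then n-BuLi, THF, −78 °C; (CH2O)n, −78 °C to rt
Reagents that add atoms: trimethylaluminium, C[Al](C)C; formaldehyde (as paraformaldehyde), C=O
Why: Zirconium-catalysed syn carboalumination of the terminal alkyne (Negishi carboalumination) puts methyl on C10 and aluminium on C1, and the derived alkenylaluminate adds to formaldehyde with retention, which fixes the E geometry of C1=C10 and brings in C2.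

Step 4
Reactants: 6 (2E,5S)-6-chloro-3-methylhex-2-ene-1,5-diol
Product: 8 (2S)-2-[(2E)-4-[(4-methoxybenzyl)oxy]-2-methylbut-2-en-1-yl]oxirane, via epoxy alcohol 7 (not isolated)
Conditions: NaH, THF, 0 °C; then 4-MeOC6H4CH2Cl, Bu4NI (cat.), DMF, rt
Reagents that add atoms: 4-methoxybenzyl chloride, COc1ccc(CCl)cc1
Why: The secondary alkoxide closes the epoxide by intramolecular SN2 displacement of chloride and the remaining primary alkoxide is benzylated (Williamson ether synthesis); the stereocentre is not a reacting centre and the E alkene rules out cyclic ether formation.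

Step 5
Reactants: 8 (2S)-2-[(2E)-4-[(4-methoxybenzyl)oxy]-2-methylbut-2-en-1-yl]oxirane; 9 (phenylselanyl)acetic acid
Product: 11 (5S)-5-[(2E)-4-[(4-methoxybenzyl)oxy]-2-methylbut-2-en-1-yl]-3-(phenylselanyl)dihydrofuran-2(3H)-one (C3 epimers), via hydroxy acid 10 (not isolated)
Conditions: 9, LiN(iPr)2 (2 equiv), THF, −78 to 0 °C; then 8, 0 °C to rt; then AcOH, THF, reflux
Reagents that add atoms: none
Why: The dianion of the selanylacetic acid opens the epoxide at its CH2 terminus (SN2 epoxide opening) and acid-catalysed lactonisation of the γ-hydroxy acid gives the γ-lactone with C8 unchanged; the former epoxide CH2 becomes C7.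

Step 6
Reactants: 11 (5S)-5-[(2E)-4-[(4-methoxybenzyl)oxy]-2-methylbut-2-en-1-yl]-3-(phenylselanyl)dihydrofuran-2(3H)-one
Product: 13 (5S)-5-[(2E)-4-[(4-methoxybenzyl)oxy]-2-methylbut-2-en-1-yl]furan-2(5H)-one, via selenoxide 12 (not isolated)
Conditions: mCPBA (1 equiv), CH2Cl2, −78 °C; then iPr2NH, −78 °C to rt
Reagents that add atoms: none
Why: Oxidation at selenium and syn elimination of the selenoxide (selenoxide elimination) can only remove a hydrogen from C7 and so should give the butenolide, while one equivalent of peracid at low temperature spares the trisubstituted alkene.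

Step 7
Reactants: 13 (5S)-5-[(2E)-4-[(4-methoxybenzyl)oxy]-2-methylbut-2-en-1-yl]furan-2(5H)-one
Product: 14 (4R,5S)-4-(1,3-dithian-2-yl)-5-[(2E)-4-[(4-methoxybenzyl)oxy]-2-methylbut-2-en-1-yl]dihydrofuran-2(3H)-one (4,5-trans)
Conditions: 1,3-dithiane, n-BuLi, THF, −30 °C; DMPU; then 13, −78 °C; AcOH
Reagents that add atoms: 1,3-dithiane, C1CSCSC1
Why: Conjugate (Michael) addition of 2-lithio-1,3-dithiane to the butenolide takes place on the face anti to the C8 side chain, which sets C7 trans to C8 and delivers C6 as a masked aldehyde.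

Step 8
Reactants: 14 (4R,5S)-4-(1,3-dithian-2-yl)-5-[(2E)-4-[(4-methoxybenzyl)oxy]-2-methylbut-2-en-1-yl]dihydrofuran-2(3H)-one
Product: 15 (2S,3R)-2-[(2E)-4-[(4-methoxybenzyl)oxy]-2-methylbut-2-en-1-yl]-5-oxotetrahydrofuran-3-carbaldehyde (2,3-trans)
Conditions: MeI, CaCO3, MeCN/H2O, 45 °C
Reagents that add atoms: water, O
Why: S-Methylation and buffered hydrolysis of the dithioacetal release the aldehyde under near-neutral conditions, so the β-acyloxy aldehyde should neither eliminate nor leave the favoured trans arrangement.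

Step 9
Reactants: 16 tert-butyldimethyl(prop-2-yn-1-yloxy)silane
Product: 17 (2Z)-2-{[(tert-butyldimethylsilyl)oxy]methyl}-3-[dimethyl(phenyl)silyl]prop-2-enal (CHO cis to silicon)
Conditions: Me2PhSiH, CO (20 atm), Rh4(CO)12 (cat.), Et3N, toluene, 100 °C
Reagents that add atoms: dimethylphenylsilane, C[SiH](C)c1ccccc1; carbon monoxide, [C-]#[O+]
Why: Rhodium-catalysed silylformylation of the terminal alkyne adds silicon to the terminal carbon and the formyl group to the internal carbon from the same side, so the formyl carbon (future C3) ends up cis to the carbon that will bond to C6.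

Step 10
Reactants: 17 (2Z)-2-{[(tert-butyldimethylsilyl)oxy]methyl}-3-[dimethyl(phenyl)silyl]prop-2-enal
Product: 18 (2E)-2-{[(tert-butyldimethylsilyl)oxy]methyl}-3-[dimethyl(phenyl)silyl]prop-2-en-1-ol (CH2OH cis to silicon)
Conditions: NaBH4, CeCl3·7H2O, MeOH, −40 °C
Reagents that add atoms: none
Why: 1,2-Reduction of the enal (Luche reduction) gives the allylic alcohol without touching the vinylsilane or the alkene geometry.

Step 11
Reactants: 18 (2E)-2-{[(tert-butyldimethylsilyl)oxy]methyl}-3-[dimethyl(phenyl)silyl]prop-2-en-1-ol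
Product: 19 (2E)-2-{[(tert-butyldimethylsilyl)oxy]methyl}-3-iodoprop-2-en-1-ol (iodine cis to CH2OH)
Conditions: NIS, 2,6-lutidine, (CF3)2CHOH, 0 °C
Reagents that add atoms: N-iodosuccinimide, O=C1CCC(=O)N1I
Why: Electrophilic ipso-iododesilylation of the vinylsilane in the fluorinated alcohol proceeds with retention, so iodine takes the place of silicon cis to the CH2OH arm.

Step 12
Reactants: 19 (2E)-2-{[(tert-butyldimethylsilyl)oxy]methyl}-3-iodoprop-2-en-1-ol
Product: 20 tert-butyl({(2E)-3-iodo-2-[(triethylsilyloxy)methyl]prop-2-en-1-yl}oxy)dimethylsilane (iodine cis to the CH2OSiEt3 arm)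
Conditions: Et3SiCl, imidazole, CH2Cl2, 0 °C
Reagents that add atoms: chlorotriethylsilane, CC[Si](Cl)(CC)CC
Why: Silyl ether formation at the primary alcohol gives an arm (future C3) that can later be freed by mild acid in the presence of TBS ethers.

Step 13
Reactants: 15 (2S,3R)-2-[(2E)-4-[(4-methoxybenzyl)oxy]-2-methylbut-2-en-1-yl]-5-oxotetrahydrofuran-3-carbaldehyde; 20 tert-butyl({(2E)-3-iodo-2-[(triethylsilyloxy)methyl]prop-2-en-1-yl}oxy)dimethylsilane
Product: 21 (4S,5S)-4-[(1R,2E)-3-{[(tert-butyldimethylsilyl)oxy]methyl}-1-hydroxy-4-[(triethylsilyl)oxy]but-2-en-1-yl]-5-[(2E)-4-[(4-methoxybenzyl)oxy]-2-methylbut-2-en-1-yl]dihydrofuran-2(3H)-one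
Conditions: CrCl2, NiCl2 (cat.), DMSO, rt
Reagents that add atoms: none
Why: Nozaki–Hiyama–Kishi coupling adds the alkenylchromium reagent to the aldehyde only and keeps the alkene geometry, and Felkin–Anh attack anti to the larger C8 branch (Re face of the aldehyde) should give the 6R carbinol.

Step 14
Reactants: 21 (the C6 alcohol from step 13)
Product: 22 (4R,5S)-4-[(1R,2E)-1-[(tert-butyldimethylsilyl)oxy]-3-{[(tert-butyldimethylsilyl)oxy]methyl}-4-[(triethylsilyl)oxy]but-2-en-1-yl]-5-[(2E)-4-[(4-methoxybenzyl)oxy]-2-methylbut-2-en-1-yl]dihydrofuran-2(3H)-one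
Conditions: TBSOTf, 2,6-lutidine, CH2Cl2, −78 to −40 °C
Reagents that add atoms: tert-butyldimethylsilyl trifluoromethanesulfonate, CC(C)(C)[Si](C)(C)OS(=O)(=O)C(F)(F)F
Why: Silyl ether formation with the silyl triflate protects the hindered secondary allylic C6 hydroxyl without disturbing the other silyl ethers.

Step 15
Reactants: 22 (the C6 TBS ether from step 14)
Product: 23 (4R,5S)-4-[(1R,2E)-1-[(tert-butyldimethylsilyl)oxy]-3-{[(tert-butyldimethylsilyl)oxy]methyl}-4-hydroxybut-2-en-1-yl]-5-[(2E)-4-[(4-methoxybenzyl)oxy]-2-methylbut-2-en-1-yl]dihydrofuran-2(3H)-one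
Conditions: PPTS (cat.), MeOH/CH2Cl2, 0 °C
Reagents that add atoms: none
Why: Acid-catalysed methanolysis cleaves the primary triethylsilyl ether much faster than primary or secondary TBS ethers (selective desilylation), which frees only the C3 hydroxyl.

Step 16
Reactants: 23 (the C3 alcohol from step 15); 24 2-nitrobenzenesulfonamide
Product: 25 (4R,5S)-4-[(1R,2E)-1-[(tert-butyldimethylsilyl)oxy]-3-{[(tert-butyldimethylsilyl)oxy]methyl}-4-{[(2-nitrophenyl)sulfonyl]amino}but-2-en-1-yl]-5-[(2E)-4-[(4-methoxybenzyl)oxy]-2-methylbut-2-en-1-yl]dihydrofuran-2(3H)-one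
Conditions: 24 (excess), PPh3, DIAD, THF, 0 °C to rt
Reagents that add atoms: none
Why: Mitsunobu N-alkylation of the acidic primary sulfonamide (Fukuyama–Mitsunobu reaction) by SN2 at the primary allylic C3; the excess of the more acidic NsNH2 should suppress a second alkylation.

Step 17
Reactants: 25 (the C3 sulfonamide from step 16)
Product: 26 (4R,5S)-4-[(1R,2E)-1-[(tert-butyldimethylsilyl)oxy]-3-{[(tert-butyldimethylsilyl)oxy]methyl}-4-{[(2-nitrophenyl)sulfonyl]amino}but-2-en-1-yl]-5-[(2E)-4-hydroxy-2-methylbut-2-en-1-yl]dihydrofuran-2(3H)-one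
Conditions: DDQ, CH2Cl2/pH 7 buffer, 0 °C
Reagents that add atoms: none
Why: Oxidative cleavage of the 4-methoxybenzyl ether by DDQ (through the benzylic oxocarbenium ion) leaves silyl ethers, sulfonamide, lactone and alkenes untouched and frees the C2 hydroxyl.

Step 18
Reactants: 26 (the C2 alcohol from step 17)
Product: 27 (6R,7R,8S)-6,15-bis[(tert-butyldimethylsilyl)oxy]-2a-[(2-nitrophenyl)sulfonyl]-2a-aza-2a-homogermacra-1(10)E,4E-dien-12,8-olide (eleven-membered ring with N between C2 and C3; C4=C5 ring-cis)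
Conditions: PPh3, DIAD, toluene/THF, 0.002 M, slow addition of 26, rt
Reagents that add atoms: none
Why: Intramolecular Fukuyama–Mitsunobu alkylation under high dilution closes the eleven-membered ring by SN2 attack of the sulfonamide nitrogen on the primary allylic C2; no stereocentre takes part.

Step 19
Reactants: 27 (the N-nosyl azacycle from step 18)
Product: 28 (6R,7R,8S)-6,15-bis[(tert-butyldimethylsilyl)oxy]-2a-aza-2a-homogermacra-1(10)E,4E-dien-12,8-olide (eleven-membered bis-allylic secondary amine; trans-fused saturated lactone)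
Conditions: PhSH, K2CO3, MeCN, rt
Reagents that add atoms: none
Why: Thiolate adds to the nitroarene (SNAr through a Meisenheimer complex) and the sulfonamide collapses with loss of SO2 to the free secondary amine (Fukuyama deprotection) under conditions that spare the lactone and the silyl ethers.

Step 20
Reactants: 28 (the eleven-membered amine from step 19)
Product: 30 (6R,7R,8S)-6,15-bis[(tert-butyldimethylsilyl)oxy]germacra-1(10)E,4E-dien-12,8-olide (ten-membered carbocycle fused to the γ-lactone; C4=C5 ring-cis), via isodiazene 29 (not isolated)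
Conditions: N-(benzyloxy)-N-(pivaloyloxy)-4-(trifluoromethyl)benzamide (1.5 equiv), THF, degassed, 45 °C
Reagents that add atoms: none
Why: Proposed new method: the amine nitrogen attacks the amide nitrogen of the anomeric amide and displaces pivalate, the resulting N-benzyloxy hydrazide eliminates benzyl 4-(trifluoromethyl)benzoate to give isodiazene 29, and loss of N2 leaves a singlet pair of allyl radicals (C2–C1–C10 and C3–C4–C5) that recombine before leaving the solvent cage. The closest known reaction type is the anomeric-amide nitrogen deletion of benzylic and small-ring secondary amines, which runs through the same isodiazene and radical pair. Ring A, the ten-membered carbocycle, closes by ring contraction, that is by intramolecular radical–radical coupling of the two CH2 termini that nitrogen had bridged, so no medium-ring entropy has to be paid here. No stereocentre is created, C6, C7 and C8 are spectators, and the E C1=C10 and ring-cis C4=C5 geometries should persist because rotation within an allyl radical is much slower than cage recombination. The selectivity needed is bond formation between C2 and C3, since coupling at C10 or C5 would instead close eight- or six-membered carbocycles; the shortest path joins the two primary termini, and C10 is tertiary while C5 sits next to the silylated C6. A [2,3] shift of the allylic isodiazene to a cyclic 1,2-diazene would lose N2 to the same radical pair and is therefore harmless.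

Step 21
Reactants: 30 (the ten-membered lactone from step 20)
Product: 31 (6R,7R,8S)-6,15-bis[(tert-butyldimethylsilyl)oxy]-13-(dimethylamino)germacra-1(10)E,4E-dien-12,8-olide (C11 epimers)
Conditions: LiN(iPr)2, THF, −78 °C; then CH2=NMe2+ I−, −78 °C to rt
Reagents that add atoms: N,N-dimethylmethyleneiminium iodide, C=[N+](C)C.[I-]
Why: The lithium enolate of the lactone is aminomethylated at C11 (Mannich reaction); the new centre at C11 is erased in the next step and C7 carries no leaving group that the enolate could expel.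

Step 22
Reactants: 31 (the Mannich base from step 21)
Product: 33 (6R,7R,8S)-6,15-bis[(tert-butyldimethylsilyl)oxy]germacra-1(10)E,4E,11(13)-trien-12,8-olide, via methiodide 32 (not isolated)
Conditions: MeI, MeOH, rt; then NaHCO3 (aq), EtOAc, rt
Reagents that add atoms: none
Why: N-Methylation followed by base-induced β-elimination of trimethylamine from the quaternary ammonium salt (E1cB, Hofmann-type elimination) gives the exocyclic C11=C13 alkene.

Step 23
Reactants: 33 (the bis-silylated methylene lactone from step 22)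
Product: 34 (6R,7S,8S)-6,15-dihydroxygermacra-1(10)E,4E,11(13)-trien-12,8-olide
Conditions: HF·pyridine, pyridine, THF, 0 °C to rt
Reagents that add atoms: none
Why: Fluoride-mediated desilylation under buffered acidic conditions removes both TBS groups without opening the lactone or adding to the methylene lactone.

Step 24
Reactants: 35 (E)-but-2-enal (crotonaldehyde)
Product: 36 (Z)-2-iodobut-2-enal
Conditions: I2, K2CO3, DMAP (cat.), THF/H2O, rt
Reagents that add atoms: iodine, II
Why: Amine-catalysed α-iodination of the enal (conjugate addition of DMAP, iodination of the enolate, elimination) gives the thermodynamically preferred Z isomer with iodine cis to methyl.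

Step 25
Reactants: 36 (Z)-2-iodobut-2-enal
Product: 37 (Z)-2-iodobut-2-en-1-ol
Conditions: NaBH4, MeOH, 0 °C
Reagents that add atoms: none
Why: Hydride 1,2-reduction of the aldehyde leaves the alkenyl iodide and its geometry intact.

Step 26
Reactants: 37 (Z)-2-iodobut-2-en-1-ol
Product: 38 (Z)-2-(hydroxymethyl)but-2-enoic acid
Conditions: Pd(OAc)2 (cat.), PPh3, K2CO3, CO (1 atm), DMF/H2O, 60 °C; then HCl (aq)
Reagents that add atoms: carbon monoxide, [C-]#[O+]; water, O
Why: Palladium-catalysed hydroxycarbonylation of the alkenyl iodide (oxidative addition, CO insertion, hydrolysis of the acylpalladium species) replaces iodine by CO2H with retention, so the carboxyl stays cis to methyl.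

Step 27
Reactants: 38 (Z)-2-(hydroxymethyl)but-2-enoic acid
Product: 39 (Z)-2-(acetoxymethyl)but-2-enoic acid
Conditions: Ac2O, pyridine, 0 °C to rt; then H2O
Reagents that add atoms: acetic anhydride, CC(=O)OC(C)=O
Why: O-Acetylation of the primary alcohol; any mixed anhydride formed at the carboxyl group is hydrolysed on aqueous work-up.

Step 28
Reactants: 34 (6R,7S,8S)-6,15-dihydroxygermacra-1(10)E,4E,11(13)-trien-12,8-olide; 39 (Z)-2-(acetoxymethyl)but-2-enoic acid
Product: 41 (6R,7S,8S)-15-{[(Z)-2-(acetoxymethyl)but-2-enoyl]oxy}-6-hydroxygermacra-1(10)E,4E,11(13)-trien-12,8-olide (CNP0184624.2), via mixed anhydride 40 (not isolated)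
Conditions: 39, 2,4,6-Cl3C6H2COCl, Et3N, toluene, rt; then 34, DMAP (cat.), −20 to 0 °C
Reagents that add atoms: none
Why: Yamaguchi esterification through the mixed anhydride should acylate the unhindered primary allylic C15 hydroxyl in preference to the hindered secondary C6 hydroxyl and does not isomerise the Z acid, so the last product is the target.

Compound list
1 | (S)-epichlorohydrin, (2S)-2-(chloromethyl)oxirane | ClC[C@@H]1CO1 | starting material
2 | ethynyltrimethylsilane | C#C[Si](C)(C)C | starting material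
3 | (S)-1-chloro-5-(trimethylsilyl)pent-4-yn-2-ol | C[Si](C)(C)C#CC[C@H](O)CCl | intermediate
4 | (S)-1-chloropent-4-yn-2-ol | C#CC[C@H](O)CCl | intermediate
5 | dimethylaluminium (2S,4E)-1-chloro-5-(dimethylalumanyl)-4-methylpent-4-en-2-olate (alkenyldimethylalane) | C[Al](C)/C=C(\C)C[C@@H](CCl)O[Al](C)C | intermediate
6 | (2E,5S)-6-chloro-3-methylhex-2-ene-1,5-diol | OC/C=C(\C)C[C@H](O)CCl | intermediate
7 | (2E)-3-methyl-4-[(2S)-oxiran-2-yl]but-2-en-1-ol (epoxy alcohol) | OC/C=C(\C)C[C@H]1CO1 | intermediate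
8 | (2S)-2-[(2E)-4-[(4-methoxybenzyl)oxy]-2-methylbut-2-en-1-yl]oxirane | COc1ccc(COC/C=C(\C)C[C@H]2CO2)cc1 | intermediate
9 | (phenylselanyl)acetic acid | OC(=O)C[Se]c1ccccc1 | starting material
10 | (4S,6E)-4-hydroxy-8-[(4-methoxybenzyl)oxy]-6-methyl-2-(phenylselanyl)oct-6-enoic acid (C2 epimers) | OC(=O)C([Se]c1ccccc1)C[C@@H](O)C/C(C)=C/COCc1ccc(OC)cc1 | intermediate
11 | (5S)-5-[(2E)-4-[(4-methoxybenzyl)oxy]-2-methylbut-2-en-1-yl]-3-(phenylselanyl)dihydrofuran-2(3H)-one (C3 epimers) | COc1ccc(COC/C=C(\C)C[C@H]2CC([Se]c3ccccc3)C(=O)O2)cc1 | intermediate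
12 | (5S)-5-[(2E)-4-[(4-methoxybenzyl)oxy]-2-methylbut-2-en-1-yl]-3-(phenylseleninyl)dihydrofuran-2(3H)-one (selenoxide) | COc1ccc(COC/C=C(\C)C[C@H]2CC([Se](=O)c3ccccc3)C(=O)O2)cc1 | intermediate
13 | (5S)-5-[(2E)-4-[(4-methoxybenzyl)oxy]-2-methylbut-2-en-1-yl]furan-2(5H)-one | COc1ccc(COC/C=C(\C)C[C@H]2C=CC(=O)O2)cc1 | intermediate
14 | (4R,5S)-4-(1,3-dithian-2-yl)-5-[(2E)-4-[(4-methoxybenzyl)oxy]-2-methylbut-2-en-1-yl]dihydrofuran-2(3H)-one (4,5-trans) | O=C1C[C@@H](C2SCCCS2)[C@H](C/C(C)=C/COCc2ccc(OC)cc2)O1 | intermediate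
15 | (2S,3R)-2-[(2E)-4-[(4-methoxybenzyl)oxy]-2-methylbut-2-en-1-yl]-5-oxotetrahydrofuran-3-carbaldehyde (2,3-trans) | O=C1C[C@@H](C=O)[C@H](C/C(C)=C/COCc2ccc(OC)cc2)O1 | intermediate
16 | tert-butyldimethyl(prop-2-yn-1-yloxy)silane | C#CCO[Si](C)(C)C(C)(C)C | starting material
17 | (2Z)-2-{[(tert-butyldimethylsilyl)oxy]methyl}-3-[dimethyl(phenyl)silyl]prop-2-enal (CHO cis to Si) | O=C/C(CO[Si](C)(C)C(C)(C)C)=C\[Si](C)(C)c1ccccc1 | intermediate
18 | (2E)-2-{[(tert-butyldimethylsilyl)oxy]methyl}-3-[dimethyl(phenyl)silyl]prop-2-en-1-ol (CH2OH cis to Si) | OC/C(CO[Si](C)(C)C(C)(C)C)=C\[Si](C)(C)c1ccccc1 | intermediate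
19 | (2E)-2-{[(tert-butyldimethylsilyl)oxy]methyl}-3-iodoprop-2-en-1-ol (I cis to CH2OH) | OC/C(CO[Si](C)(C)C(C)(C)C)=C\I | intermediate
20 | tert-butyl({(2E)-3-iodo-2-[(triethylsilyloxy)methyl]prop-2-en-1-yl}oxy)dimethylsilane (I cis to CH2OSiEt3) | CC[Si](CC)(CC)OC/C(CO[Si](C)(C)C(C)(C)C)=C\I | intermediate
21 | (4S,5S)-4-[(1R,2E)-3-{[(tert-butyldimethylsilyl)oxy]methyl}-1-hydroxy-4-[(triethylsilyl)oxy]but-2-en-1-yl]-5-[(2E)-4-[(4-methoxybenzyl)oxy]-2-methylbut-2-en-1-yl]dihydrofuran-2(3H)-one | O=C1C[C@@H]([C@H](O)/C=C(\CO[Si](CC)(CC)CC)CO[Si](C)(C)C(C)(C)C)[C@H](C/C(C)=C/COCc2ccc(OC)cc2)O1 | intermediate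
22 | (4R,5S)-4-[(1R,2E)-1-[(tert-butyldimethylsilyl)oxy]-3-{[(tert-butyldimethylsilyl)oxy]methyl}-4-[(triethylsilyl)oxy]but-2-en-1-yl]-5-[(2E)-4-[(4-methoxybenzyl)oxy]-2-methylbut-2-en-1-yl]dihydrofuran-2(3H)-one | O=C1C[C@@H]([C@H](O[Si](C)(C)C(C)(C)C)/C=C(\CO[Si](CC)(CC)CC)CO[Si](C)(C)C(C)(C)C)[C@H](C/C(C)=C/COCc2ccc(OC)cc2)O1 | intermediate
23 | (4R,5S)-4-[(1R,2E)-1-[(tert-butyldimethylsilyl)oxy]-3-{[(tert-butyldimethylsilyl)oxy]methyl}-4-hydroxybut-2-en-1-yl]-5-[(2E)-4-[(4-methoxybenzyl)oxy]-2-methylbut-2-en-1-yl]dihydrofuran-2(3H)-one | O=C1C[C@@H]([C@H](O[Si](C)(C)C(C)(C)C)/C=C(\CO)CO[Si](C)(C)C(C)(C)C)[C@H](C/C(C)=C/COCc2ccc(OC)cc2)O1 | intermediate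
24 | 2-nitrobenzenesulfonamide | NS(=O)(=O)c1ccccc1[N+](=O)[O-] | starting material
25 | (4R,5S)-4-[(1R,2E)-1-[(tert-butyldimethylsilyl)oxy]-3-{[(tert-butyldimethylsilyl)oxy]methyl}-4-{[(2-nitrophenyl)sulfonyl]amino}but-2-en-1-yl]-5-[(2E)-4-[(4-methoxybenzyl)oxy]-2-methylbut-2-en-1-yl]dihydrofuran-2(3H)-one | O=C1C[C@@H]([C@H](O[Si](C)(C)C(C)(C)C)/C=C(\CNS(=O)(=O)c2ccccc2[N+](=O)[O-])CO[Si](C)(C)C(C)(C)C)[C@H](C/C(C)=C/COCc2ccc(OC)cc2)O1 | intermediate
26 | (4R,5S)-4-[(1R,2E)-1-[(tert-butyldimethylsilyl)oxy]-3-{[(tert-butyldimethylsilyl)oxy]methyl}-4-{[(2-nitrophenyl)sulfonyl]amino}but-2-en-1-yl]-5-[(2E)-4-hydroxy-2-methylbut-2-en-1-yl]dihydrofuran-2(3H)-one | O=C1C[C@@H]([C@H](O[Si](C)(C)C(C)(C)C)/C=C(\CNS(=O)(=O)c2ccccc2[N+](=O)[O-])CO[Si](C)(C)C(C)(C)C)[C@H](C/C(C)=C/CO)O1 | intermediate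
27 | (6R,7R,8S)-6,15-bis[(tert-butyldimethylsilyl)oxy]-2a-[(2-nitrophenyl)sulfonyl]-2a-aza-2a-homogermacra-1(10)E,4E-dien-12,8-olide | C1C(=O)O[C@H]2C/C(C)=C/CN(S(=O)(=O)c3ccccc3[N+](=O)[O-])C/C(CO[Si](C)(C)C(C)(C)C)=C\[C@@H](O[Si](C)(C)C(C)(C)C)[C@H]12 | intermediate
28 | (6R,7R,8S)-6,15-bis[(tert-butyldimethylsilyl)oxy]-2a-aza-2a-homogermacra-1(10)E,4E-dien-12,8-olide (key-step precursor) | C1C(=O)O[C@H]2C/C(C)=C/CNC/C(CO[Si](C)(C)C(C)(C)C)=C\[C@@H](O[Si](C)(C)C(C)(C)C)[C@H]12 | intermediate
29 | isodiazene (N-nitrene, 1,1-diazene) of 28 | C1C(=O)O[C@H]2C/C(C)=C/C[N+](=[N-])C/C(CO[Si](C)(C)C(C)(C)C)=C\[C@@H](O[Si](C)(C)C(C)(C)C)[C@H]12 | intermediate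
30 | (6R,7R,8S)-6,15-bis[(tert-butyldimethylsilyl)oxy]germacra-1(10)E,4E-dien-12,8-olide (key-step product; C4=C5 ring-cis) | C1C(=O)O[C@H]2C/C(C)=C/CC/C(CO[Si](C)(C)C(C)(C)C)=C\[C@@H](O[Si](C)(C)C(C)(C)C)[C@H]12 | intermediate
31 | (6R,7R,8S)-6,15-bis[(tert-butyldimethylsilyl)oxy]-13-(dimethylamino)germacra-1(10)E,4E-dien-12,8-olide (C11 epimers) | CN(C)CC1C(=O)O[C@H]2C/C(C)=C/CC/C(CO[Si](C)(C)C(C)(C)C)=C\[C@@H](O[Si](C)(C)C(C)(C)C)[C@H]12 | intermediate
32 | N-methyl ammonium iodide (methiodide) of 31 | C[N+](C)(C)CC1C(=O)O[C@H]2C/C(C)=C/CC/C(CO[Si](C)(C)C(C)(C)C)=C\[C@@H](O[Si](C)(C)C(C)(C)C)[C@H]12.[I-] | intermediate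
33 | (6R,7R,8S)-6,15-bis[(tert-butyldimethylsilyl)oxy]germacra-1(10)E,4E,11(13)-trien-12,8-olide | C=C1C(=O)O[C@H]2C/C(C)=C/CC/C(CO[Si](C)(C)C(C)(C)C)=C\[C@@H](O[Si](C)(C)C(C)(C)C)[C@H]12 | intermediate
34 | (6R,7S,8S)-6,15-dihydroxygermacra-1(10)E,4E,11(13)-trien-12,8-olide | C=C1C(=O)O[C@H]2C/C(C)=C/CC/C(CO)=C\[C@@H](O)[C@H]12 | intermediate
35 | (E)-but-2-enal (crotonaldehyde) | C/C=C/C=O | starting material
36 | (Z)-2-iodobut-2-enal | C/C=C(\I)C=O | intermediate
37 | (Z)-2-iodobut-2-en-1-ol | C/C=C(\I)CO | intermediate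
38 | (Z)-2-(hydroxymethyl)but-2-enoic acid | C/C=C(\C(=O)O)CO | intermediate
39 | (Z)-2-(acetoxymethyl)but-2-enoic acid | C/C=C(\C(=O)O)COC(C)=O | intermediate
40 | (Z)-2-(acetoxymethyl)but-2-enoic 2,4,6-trichlorobenzoic anhydride | C/C=C(\C(=O)OC(=O)c1c(Cl)cc(Cl)cc1Cl)COC(C)=O | intermediate
41 | (6R,7S,8S)-15-{[(Z)-2-(acetoxymethyl)but-2-enoyl]oxy}-6-hydroxygermacra-1(10)E,4E,11(13)-trien-12,8-olide (CNP0184624.2) | C=C1C(=O)O[C@H]2C/C(C)=C/CC/C(COC(=O)/C(=C\C)COC(C)=O)=C\[C@@H](O)[C@H]12 | target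

Total step count: 28. Longest linear sequence: 20 steps (steps 1–8, 13–23 and 28); steps 9–12 and 24–27 make the two side fragments.

Steps most likely to fail

Step 20 (key step). The radical pair may escape the cage, couple at C10 or C5, or disproportionate to dienes instead of closing ring A, and the amine may be consumed without clean isodiazene formation. The fallback forms the C2–C3 bond by the established intramolecular alkylation of an allylic sulfone and sets out from 23. Mitsunobu thioetherification with thiophenol gives the allylic phenyl sulfide F1. Oxidation with H2O2 and (NH4)6Mo7O24 gives the phenyl sulfone F2. DDQ then frees the C2 hydroxyl to give the sulfonyl alcohol F3, and CBr4/PPh3 turns it into the allylic bromide F4. KN(SiMe3)2 in dilute THF at −78 °C closes the ten-membered ring by attack of the C3 sulfonyl carbanion on C2, giving the cyclic sulfone F5. Reductive desulfonylation with Na(Hg) and Na2HPO4 in MeOH returns to the route at 30.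

Step 18. Ring closure to the eleven-membered ring may lose out to intermolecular alkylation (oligomers) because the activated alcohol is short-lived. The fallback separates activation from ring closure and sets out from 26. CBr4/PPh3 gives the allylic bromide F6, which is added slowly to Cs2CO3 and Bu4NI in dilute MeCN at 50 °C. SN2 displacement by the caesium sulfonamide then closes the ring and returns to the route at 27.

Step 13. Facial selectivity at the aldehyde may be poor, because both branches at C7 are ring carbons, giving a mixture of C6 epimers. The fallback sets C6 by reagent control and starts from the epimer mixture of 21. Oxidation with the triacetoxy periodinane (1,1,1-triacetoxy-1,1-dihydro-1,2-benziodoxol-3(1H)-one) gives the enone F7. CBS reduction with BH3·SMe2 and (R)-2-methyl-CBS-oxazaborolidine should deliver hydride to the Si face of the ketone if, as is usual for enones, the alkenyl group takes the large-group position. This returns to the route at 21.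

Further compounds
F1 | step 20 | (4R,5S)-4-[(1R,2Z)-1-[(tert-butyldimethylsilyl)oxy]-3-{[(tert-butyldimethylsilyl)oxy]methyl}-4-(phenylsulfanyl)but-2-en-1-yl]-5-[(2E)-4-[(4-methoxybenzyl)oxy]-2-methylbut-2-en-1-yl]dihydrofuran-2(3H)-one | O=C1C[C@@H]([C@H](O[Si](C)(C)C(C)(C)C)/C=C(\CSc2ccccc2)CO[Si](C)(C)C(C)(C)C)[C@H](C/C(C)=C/COCc2ccc(OC)cc2)O1
F2 | step 20 | phenyl sulfone corresponding to F1 | O=C1C[C@@H]([C@H](O[Si](C)(C)C(C)(C)C)/C=C(\CS(=O)(=O)c2ccccc2)CO[Si](C)(C)C(C)(C)C)[C@H](C/C(C)=C/COCc2ccc(OC)cc2)O1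
F3 | step 20 | sulfonyl alcohol, F2 with the C2 hydroxyl free | O=C1C[C@@H]([C@H](O[Si](C)(C)C(C)(C)C)/C=C(\CS(=O)(=O)c2ccccc2)CO[Si](C)(C)C(C)(C)C)[C@H](C/C(C)=C/CO)O1
F4 | step 20 | allylic bromide, F3 with bromine at C2 | O=C1C[C@@H]([C@H](O[Si](C)(C)C(C)(C)C)/C=C(\CS(=O)(=O)c2ccccc2)CO[Si](C)(C)C(C)(C)C)[C@H](C/C(C)=C/CBr)O1
F5 | step 20 | (6R,7R,8S)-6,15-bis[(tert-butyldimethylsilyl)oxy]-3-(phenylsulfonyl)germacra-1(10)E,4Z-dien-12,8-olide (C3 epimers) | C1C(=O)O[C@H]2C/C(C)=C/CC(S(=O)(=O)c3ccccc3)/C(CO[Si](C)(C)C(C)(C)C)=C\[C@@H](O[Si](C)(C)C(C)(C)C)[C@H]12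
F6 | step 18 | allylic bromide, 26 with bromine in place of the C2 hydroxyl | O=C1C[C@@H]([C@H](O[Si](C)(C)C(C)(C)C)/C=C(\CNS(=O)(=O)c2ccccc2[N+](=O)[O-])CO[Si](C)(C)C(C)(C)C)[C@H](C/C(C)=C/CBr)O1
F7 | step 13 | enone, 21 with a ketone at C6 | O=C1C[C@@H](C(=O)/C=C(\CO[Si](CC)(CC)CC)CO[Si](C)(C)C(C)(C)C)[C@H](C/C(C)=C/COCc2ccc(OC)cc2)O1
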